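Electrophile is conserved, so whatever a reading shows neither as electrophile nor as target has gone elsewhere, and in birch that unread part grows from 5.80% at 0.833 min to 48.9% at 8.00 min.

the same everywhere: electrophile 19 mM; scavenger 28.5 mM

| charge | nucleophile | gas | remark | time |
|---|---|---|---|---|
| birch | 25 mM | 1 mM (held) | run made earlier |  |
| alder | 74 mM | 1 mM (held) | run made earlier |  |
| east | 21.0 mM | 1.0 mM (held) |  | 10 min |
| west | 31.0 mM | 1.0 mM (held) |  | 10 min |
| south-east | 47.0 mM | 1.0 mM (held) |  | 10 min |

- birch (time / min: electrophile / %, target / %): 0.833: 66.1, 28.1; 2.50: 38.9, 41.8; 5.00: 20.7, 41.9; 8.00: 11.0, 40.1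
- alder (time / min: electrophile / %, target / %): 0.500: 44.5, 50.9; 1.33: 11.4, 76.3; 3.00: 1.6, 83.1; 8.00: 0, 83.9

(each reading ± 1 percentage point)

- at the start none of the gas is in solution

- part of the electrophile that has reacted at the end, east
- part of the electrophile that has reacted at the end, west
- part of the electrophile that has reacted at the end, south-east
- what raising the concentration of nucleophile from its lowest to its highest value here does to the part of the electrophile that has reacted (changes below 5 percentage points count as none) (it rises / no change / it falls)

In the first instants nucleophile attacks electrophile. The first alder reading, with c(nucleophile) taken at its mean for one nucleophile per step, gives a rate constant of 0.0236 mM⁻¹ min⁻¹.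

In the middle the unread part is taken to grow with electrophile times target, as if each loss removed one of each. Birch gives a rate constant of 0.0153 mM⁻¹ min⁻¹ between 2.50 min and 5.00 min. The ratio of the two constants is the selectivity factor S, 1.54. Electrophile stands in both rates and cancels, so an electrophile makes target or destroys it at the odds S·c(nucleophile)/c(target). Target stops growing at odds of one, and control changes hands there.

Birch target is flat at 5.00 min with c(target) at 7.96 mM, so c(nucleophile) there is near 5.16 mM. That is less than the 13.5 mM that one nucleophile per step would leave. Counting two unread units as one step, each step takes 1.72 nucleophile.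

At the end birch electrophile still falls at 0.211 min⁻¹. With S and that take held, the crossing target scales with the nucleophile charge, so my own reckoning scales the birch exponent, extended to 10 min, by charge. It gives 89.0%, 96.2% and 99.3%.

The forecast says 91.5%, 94.5% and 99%, with the trend it rises, and holds the nucleophile “most likely eaten by the scavenger”. My east figure lies lower, and my west figure higher.

    electrophile + nucleophile → acid set free + target (k = 0.432 M⁻¹ s⁻¹)
    nucleophile + acid set free ⇌ protonated nucleophile, settled at all times (K = 3.80 × 10⁵ M⁻¹)
    acid set free + free base ⇌ salt of the base, settled at all times (K = 1200 M⁻¹)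
    acid set free + free base ⇌ idle adduct, settled at all times (K = 570 M⁻¹)
    acid set free + scavenger → scavenged by-product (k = 40.3 M⁻¹ s⁻¹)
    gas ⇌ free base, rate k6*(csat - [free base]) (kL = 0.114 s⁻¹)
    electrophile + target → side product (k = 0.224 M⁻¹ s⁻¹)

The flask gives 86.0% in east, 96.6% in west and 99.8% in south-east, and the trend is it rises, by 14 percentage points, with the forecast for east too high by 5.5 points. East at 5.00 min has 12.6% of its nucleophile free and target at 34.3%, so the odds stand at 0.625, and target reads 32.3% at 10.0 min. In a neighbour of south-east charged with 48 mM of electrophile, the odds at 10.0 min are 0.547, with target at 18.1% and side product at 75.0%.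

The earlier runs and the new flask were generated by integration with made-up constants, noise included.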